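**Assumption and shorthand (one line):** C1–C8a are the locants of the tetralone core of the target (C1 ring ketone, C3 carbinol, C4 aroyl-bearing carbon), and the target is read as (3R,4S) with 3-OH cis to the 4-aroyl group; Ar1 = 2,4-bis(benzyloxy)-6-bromophenyl, Ar2 = 2,4-bis(benzyloxy)-6-{[4-(benzyloxy)-2-oxo-2H-pyran-6-yl]methyl}phenyl; compounds 1 and 13 and all reagents in the Conditions lines are bought.

## Retrosynthetic overview

1. Target 20 comes from pentabenzyl ether 19 by hydrogenolysis, and 19 from carbinol 18 by oxidation at C1; the C1 carbinol is a traceless stereocontrol element.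
2. Key disconnection: the aldol array of 18 is hidden in a cis-fused isoxazoline, whose C4–C(aroyl) and C3–O bonds are made in one magnesium-alkoxide-directed nitrile oxide cycloaddition of dihydronaphthalenol 8 with aryl nitrile oxide 10. No C3–C4 aldol bond is ever formed.
3. The pyranone is joined after the cycloaddition by Pd-catalysed coupling of the aryl bromide with a pyranylmethylzinc reagent.
4. Both 8 and 10 come from one bromo aldehyde 4: 8 by vinylation, Brown methallylation (sets C1) and ring-closing metathesis; 10 by oximation and oxidation.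
5. Ring order: rings A and C and the pyranone are bought as aromatic units; ring B is closed by metathesis; the isoxazoline ring is formed, then opened.

## Route

Step 1
Reactants: 1 5-bromobenzene-1,3-diol
Product: 2 1,3-bis(benzyloxy)-5-bromobenzene
Conditions: BnBr (2.2 equiv), K2CO3, DMF, 60 °C
Reagents that add atoms: benzyl bromide, BrCc1ccccc1
Why: Williamson etherification of both phenols, with benzyl chosen so that all five aryl/pyranone ethers fall in one neutral hydrogenolysis at the end.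

Step 2
Reactants: 2 1,3-bis(benzyloxy)-5-bromobenzene
Product: 4 2,4-bis(benzyloxy)-6-bromobenzaldehyde, via aryl iminium chloride 3 (not isolated)
Conditions: POCl3, DMF, 0 → 80 °C; then H2O
Reagents that add atoms: N,N-dimethylformamide, CN(C)C=O; water, O
Why: Vilsmeier–Haack formylation goes ortho/para to the two ether oxygens at the position next to Br, the site between the two benzyloxy groups being more hindered, as is usual for 5-haloresorcinol diethers.

Step 3
Reactants: 4 2,4-bis(benzyloxy)-6-bromobenzaldehyde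
Product: 5 2,4-bis(benzyloxy)-6-ethenylbenzaldehyde
Conditions: Bu3SnCH=CH2, Pd(PPh3)4 (5 mol%), toluene, 100 °C
Reagents that add atoms: tributyl(vinyl)stannane, C=C[Sn](CCCC)(CCCC)CCCC
Why: Stille coupling of the aryl bromide, to which the aldehyde is inert.

Step 4
Reactants: 5 2,4-bis(benzyloxy)-6-ethenylbenzaldehyde
Product: 7 (1S)-1-[2,4-bis(benzyloxy)-6-ethenylphenyl]-3-methylbut-3-en-1-ol, via diisopinocampheylborinate ester 6 (not isolated)
Conditions: (−)-Ipc2BOMe [from (+)-α-pinene], CH2=C(CH3)CH2MgCl, Et2O, −78 °C → rt; then 5, −78 °C; NaOH, H2O2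
Reagents that add atoms: 2-methylallylmagnesium chloride, CC(=C)C[Mg]Cl
Why: Brown asymmetric methallylboration through a chair Zimmerman–Traxler transition state, in which the (+)-α-pinene-derived borane attacks the Si face of aryl aldehydes and so gives the (S)-carbinol at C1, a centre that only steers step 8 and is erased in step 12 (the sense is confirmed on 7 by Mosher ester analysis).

Step 5
Reactants: 7 (1S)-1-[2,4-bis(benzyloxy)-6-ethenylphenyl]-3-methylbut-3-en-1-ol
Product: 8 (1S)-6,8-bis(benzyloxy)-3-methyl-1,2-dihydronaphthalen-1-ol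
Conditions: second-generation Grubbs catalyst RuCl2(=CHPh)(H2IMes)(PCy3) (5 mol%), CH2Cl2, 40 °C; chromatography on Et3N-washed silica
Reagents that add atoms: none
Why: ring-closing metathesis of the styrene with the 1,1-disubstituted alkene closes ring B as the trisubstituted cyclic styrene, driven by loss of ethylene, and leaves C1 untouched.

Step 6
Reactants: 4 2,4-bis(benzyloxy)-6-bromobenzaldehyde
Product: 9 (E)-2,4-bis(benzyloxy)-6-bromobenzaldehyde oxime
Conditions: NH2OH·HCl, NaOAc, EtOH/H2O, rt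
Reagents that add atoms: hydroxylamine hydrochloride, Cl.NO
Why: oxime condensation of the aldehyde.

Step 7
Reactants: 9 (E)-2,4-bis(benzyloxy)-6-bromobenzaldehyde oxime
Product: 10 2,4-bis(benzyloxy)-6-bromobenzonitrile oxide
Conditions: PhI(OAc)2, MeOH/CH2Cl2, 0 °C
Reagents that add atoms: none
Why: hypervalent-iodine dehydrogenation of the aldoxime gives a nitrile oxide that is flanked by Br and OBn and therefore, like mesityl- or 2,6-dichlorobenzonitrile oxide, resists dimerisation and can be isolated, while avoiding the ring halogenation that N-halo reagents would cause on this electron-rich arene.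

Step 8
Reactants: 8 (1S)-6,8-bis(benzyloxy)-3-methyl-1,2-dihydronaphthalen-1-ol; 10 2,4-bis(benzyloxy)-6-bromobenzonitrile oxide
Product: 12 (1S,3R,4R)-isoxazoline-fused tetralin-1-ol bearing Ar1 on the C=N carbon, via bromomagnesium alkoxide 11 (not isolated)
Conditions: EtMgBr (1.0 equiv), CH2Cl2, 0 °C; then 10 (1.3 equiv), 0 °C → rt; H2O
Reagents that add atoms: none
Why: Kanemasa-type magnesium-alkoxide-directed 1,3-dipolar cycloaddition, in which the C1–OMgBr group (held pseudoaxial by peri strain with the 8-benzyloxy group) binds the nitrile oxide oxygen and delivers it to C3 on its own face while the carbon terminus bonds to the less substituted C4, so the suprafacial addition sets C3 (R) and the C4–C bond cis to the C3–O bond and both syn to the (1S)-oxygen, with the regiochemistry that trisubstituted alkenes prefer anyway (O to the more substituted carbon).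

Step 9
Reactants: 13 4-hydroxy-6-methyl-2H-pyran-2-one
Product: 14 4-(benzyloxy)-6-methyl-2H-pyran-2-one
Conditions: BnOH, PPh3, DIAD, THF, 0 °C → rt
Reagents that add atoms: benzyl alcohol, OCc1ccccc1
Why: Mitsunobu O-alkylation of the acidic vinylogous acid OH gives the 4-benzyl ether and avoids the C3-benzylation seen with benzyl halides and base.

Step 10
Reactants: 12 (1S,3R,4R)-isoxazoline-fused tetralin-1-ol bearing Ar1; 14 4-(benzyloxy)-6-methyl-2H-pyran-2-one
Product: 16 (1S,3R,4R)-isoxazoline-fused tetralin-1-ol bearing Ar2 on the C=N carbon, via pyranylmethylzinc chloride 15 (not isolated)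
Conditions: 14 (3 equiv), LiN(SiMe3)2, THF, −78 °C; ZnCl2, → 0 °C; then 12, Pd2(dba)3 (2.5 mol%), SPhos (10 mol%), 60 °C
Reagents that add atoms: none
Why: Proposed new method: amide-base deprotonation of the vinylogous 6-methyl group and transmetalation to zinc gives a soft trienolate that should transfer to the aryl palladium bromide formed by oxidative addition to zerovalent palladium and reductively eliminate at the terminal CH2, the only site that restores the pyranone conjugation, the closest known reactions being the Pd-catalysed arylation of Reformatsky-type zinc enolates and the γ-arylation of dienolates (Negishi-type coupling); the isoxazoline N–O bond and the C1 alkoxide are inert to the weakly basic zinc reagent used in excess.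

Step 11
Reactants: 16 (1S,3R,4R)-isoxazoline-fused tetralin-1-ol bearing Ar2
Product: 18 (1S,3R,4S)-4-(Ar2-carbonyl)-6,8-bis(benzyloxy)-3-methyl-1,2,3,4-tetrahydronaphthalene-1,3-diol, via beta-hydroxy ketimine 17 (not isolated)
Conditions: Mo(CO)6, MeCN/H2O (15:1), 80 °C
Reagents that add atoms: water, O
Why: Mo(CO)6-mediated reductive N–O cleavage of the isoxazoline and in situ hydrolysis of the ketimine (isoxazoline as latent aldol) release the β-hydroxy ketone under neutral conditions without touching a bond at C3 or C4, so the cis relationship is carried over intact (C4 becomes S only because the CIP priorities change).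

Step 12
Reactants: 18 (1S,3R,4S)-4-(Ar2-carbonyl)-6,8-bis(benzyloxy)-3-methyl-1,2,3,4-tetrahydronaphthalene-1,3-diol
Product: 19 (3R,4S)-4-(Ar2-carbonyl)-6,8-bis(benzyloxy)-3-hydroxy-3-methyl-3,4-dihydronaphthalen-1(2H)-one
Conditions: Dess–Martin periodinane, pyridine, CH2Cl2, 0 °C
Reagents that add atoms: none
Why: Dess–Martin oxidation takes the secondary benzylic C1 carbinol to the ketone and cannot touch the tertiary C3–OH, and the cold, buffered, base-free medium avoids retro-aldol cleavage, C4 epimerisation and dehydration to the naphthol.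

Step 13
Reactants: 19 (3R,4S)-4-(Ar2-carbonyl)-6,8-bis(benzyloxy)-3-hydroxy-3-methyl-3,4-dihydronaphthalen-1(2H)-one
Product: 20 (3R,4S)-4-{2,4-dihydroxy-6-[(4-hydroxy-2-oxo-2H-pyran-6-yl)methyl]benzoyl}-3,6,8-trihydroxy-3-methyl-3,4-dihydronaphthalen-1(2H)-one
Conditions: H2 (1 atm), Pd/C (10%), EtOAc/MeOH, rt; stop at full debenzylation
Reagents that add atoms: none
Why: catalytic hydrogenolysis removes the four aryl benzyl ethers and the pyranone benzyl ether under neutral conditions that leave the acid- and base-sensitive β-hydroxy ketone, the hydrogen-bonded aryl ketones and both stereocentres unchanged.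

## Compound list

1 | 5-bromobenzene-1,3-diol | Oc1cc(O)cc(Br)c1 | starting material
2 | 1,3-bis(benzyloxy)-5-bromobenzene | Brc1cc(OCc2ccccc2)cc(OCc2ccccc2)c1 | intermediate
3 | N-{[2,4-bis(benzyloxy)-6-bromophenyl]methylidene}-N-methylmethanaminium chloride | C[N+](C)=Cc1c(Br)cc(OCc2ccccc2)cc1OCc1ccccc1.[Cl-] | intermediate
4 | 2,4-bis(benzyloxy)-6-bromobenzaldehyde | O=Cc1c(Br)cc(OCc2ccccc2)cc1OCc1ccccc1 | intermediate
5 | 2,4-bis(benzyloxy)-6-ethenylbenzaldehyde | O=Cc1c(C=C)cc(OCc2ccccc2)cc1OCc1ccccc1 | intermediate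
6 | O-diisopinocampheylboryl derivative (borinate ester) of 7 | CC(=C)C[C@H](OB([C@@H]1C[C@@H]2C[C@@H](C2(C)C)[C@H]1C)[C@@H]1C[C@@H]2C[C@@H](C2(C)C)[C@H]1C)c1c(C=C)cc(OCc2ccccc2)cc1OCc1ccccc1 | intermediate
7 | (1S)-1-[2,4-bis(benzyloxy)-6-ethenylphenyl]-3-methylbut-3-en-1-ol | CC(=C)C[C@H](O)c1c(C=C)cc(OCc2ccccc2)cc1OCc1ccccc1 | intermediate
8 | (1S)-6,8-bis(benzyloxy)-3-methyl-1,2-dihydronaphthalen-1-ol | CC1=Cc2cc(OCc3ccccc3)cc(OCc3ccccc3)c2[C@@H](O)C1 | intermediate
9 | (E)-2,4-bis(benzyloxy)-6-bromobenzaldehyde oxime | O/N=C/c1c(Br)cc(OCc2ccccc2)cc1OCc1ccccc1 | intermediate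
10 | 2,4-bis(benzyloxy)-6-bromobenzonitrile oxide | [O-][N+]#Cc1c(Br)cc(OCc2ccccc2)cc1OCc1ccccc1 | intermediate
11 | bromomagnesium alkoxide of 8 | CC1=Cc2cc(OCc3ccccc3)cc(OCc3ccccc3)c2[C@@H](O[Mg]Br)C1 | intermediate
12 | (1S,3R,4R)-6,8-bis(benzyloxy)-3-methyl-1,2,3,4-tetrahydronaphthalen-1-ol with C3 and C4 bridged as a cis-fused 2-isoxazoline (C3–O–N=C(Ar1)–C4), 1-OH cis to the ring oxygen | C[C@@]12C[C@H](O)c3c(OCc4ccccc4)cc(OCc4ccccc4)cc3[C@@H]1C(=NO2)c1c(Br)cc(OCc2ccccc2)cc1OCc1ccccc1 | intermediate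
13 | 4-hydroxy-6-methyl-2H-pyran-2-one (triacetic acid lactone) | Cc1cc(O)cc(=O)o1 | starting material
14 | 4-(benzyloxy)-6-methyl-2H-pyran-2-one | Cc1cc(OCc2ccccc2)cc(=O)o1 | intermediate
15 | {[4-(benzyloxy)-2-oxo-2H-pyran-6-yl]methyl}zinc chloride | Cl[Zn]Cc1cc(OCc2ccccc2)cc(=O)o1 | intermediate
16 | (1S,3R,4R)-isoxazoline-fused tetralin-1-ol as 12 but with Ar2 on the C=N carbon | C[C@@]12C[C@H](O)c3c(OCc4ccccc4)cc(OCc4ccccc4)cc3[C@@H]1C(=NO2)c1c(Cc2cc(OCc4ccccc4)cc(=O)o2)cc(OCc2ccccc2)cc1OCc1ccccc1 | intermediate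
17 | (1S,3R,4R)-6,8-bis(benzyloxy)-4-[imino(Ar2)methyl]-3-methyl-1,2,3,4-tetrahydronaphthalene-1,3-diol (N–H ketimine) | C[C@@]1(O)C[C@H](O)c2c(OCc3ccccc3)cc(OCc3ccccc3)cc2[C@@H]1C(=N)c1c(Cc2cc(OCc3ccccc3)cc(=O)o2)cc(OCc2ccccc2)cc1OCc1ccccc1 | intermediate
18 | (1S,3R,4S)-4-(Ar2-carbonyl)-6,8-bis(benzyloxy)-3-methyl-1,2,3,4-tetrahydronaphthalene-1,3-diol | C[C@@]1(O)C[C@H](O)c2c(OCc3ccccc3)cc(OCc3ccccc3)cc2[C@@H]1C(=O)c1c(Cc2cc(OCc3ccccc3)cc(=O)o2)cc(OCc2ccccc2)cc1OCc1ccccc1 | intermediate
19 | (3R,4S)-4-(Ar2-carbonyl)-6,8-bis(benzyloxy)-3-hydroxy-3-methyl-3,4-dihydronaphthalen-1(2H)-one (pentabenzyl ether of the target) | C[C@@]1(O)CC(=O)c2c(OCc3ccccc3)cc(OCc3ccccc3)cc2[C@@H]1C(=O)c1c(Cc2cc(OCc3ccccc3)cc(=O)o2)cc(OCc2ccccc2)cc1OCc1ccccc1 | intermediate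
20 | (3R,4S)-4-{2,4-dihydroxy-6-[(4-hydroxy-2-oxo-2H-pyran-6-yl)methyl]benzoyl}-3,6,8-trihydroxy-3-methyl-3,4-dihydronaphthalen-1(2H)-one (CNP0197349.1) | C[C@@]1(O)CC(=O)c2c(O)cc(O)cc2[C@@H]1C(=O)c1c(O)cc(O)cc1Cc1cc(O)cc(=O)o1 | target

## Step count and risks

Total step count: 13.
Longest linear sequence: 10 steps (steps 1, 2, 3, 4, 5, 8, 10, 11, 12, 13).

**Most likely to fail, 1: step 8 (directed cycloaddition).** The hindered nitrile oxide may add slowly to the trisubstituted alkene, or magnesium delivery may give poor facial selectivity. The fallback replaces chelation control by steric control in the enantiomeric C1 series. It sets out from 5: methallylation with the borane made from (+)-Ipc2BOMe gives (1R)-1-[2,4-bis(benzyloxy)-6-ethenylphenyl]-3-methylbut-3-en-1-ol F1. Silylation (TBSOTf, 2,6-lutidine) gives its tert-butyldimethylsilyl ether F2, and ring-closing metathesis gives the (1R)-1-silyloxy-3-methyl-1,2-dihydronaphthalene F3. Heating F3 with 10 in toluene at 80 °C without any metal lets the dipole add anti to the pseudoaxial silyloxy group (as electrophiles add anti to an axial homoallylic substituent in cyclohexenes), giving the (1R,3R,4R) silyl ether cycloadduct F4. Bu4NF/AcOH gives the (1R,3R,4R) alcohol F5, the C1 epimer of 12. F5 is taken through the operations of steps 10 and 11 to the coupled isoxazoline F6 and the (1R,3R,4S) diol ketone F7. Dess–Martin oxidation of F7 erases C1, and the route comes back at 19.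

**Most likely to fail, 2: step 10 (arylation of the pyranone zinc trienolate).** Coupling may occur at the wrong carbon or stall on the hindered, chelating aryl bromide. The fallback builds the pyranone on the arene instead of coupling it. It sets out from 12: Pd-catalysed arylation of the Reformatsky-type reagent BrZnCH2C(O)N(OMe)CH3 gives the aryl N-methoxy-N-methylacetamide F8. Acylation of the lithium dienolate of 2,2,6-trimethyl-4H-1,3-dioxin-4-one (excess, THF, −78 °C) by F8 gives the β-keto dioxinone F9. Thermolysis in toluene at 110 °C (loss of acetone, acylketene, ring closure by the enol oxygen) gives the 4-hydroxypyranone F10. O-benzylation (BnBr, K2CO3, acetone) brings the route back at 16.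

**Most likely to fail, 3: step 11 (N–O cleavage and hydrolysis).** The di-ortho-substituted ketimine may hydrolyse slowly, and 80 °C may cause dehydration. The fallback inverts the order and unmasks by catalytic hydrogenolysis at room temperature. It sets out from 16: Dess–Martin oxidation gives the (3R,4R) isoxazoline-fused tetralone F11. Treatment with H2 (1 atm), Raney Ni and B(OH)3 in MeOH/H2O at rt cleaves the N–O bond and hydrolyses the imine, and the route comes back at 19.

## Further compounds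

F1 | step 8 | (1R)-1-[2,4-bis(benzyloxy)-6-ethenylphenyl]-3-methylbut-3-en-1-ol | CC(=C)C[C@@H](O)c1c(C=C)cc(OCc2ccccc2)cc1OCc1ccccc1
F2 | step 8 | tert-butyldimethylsilyl ether of F1 | CC(=C)C[C@@H](O[Si](C)(C)C(C)(C)C)c1c(C=C)cc(OCc2ccccc2)cc1OCc1ccccc1
F3 | step 8 | (1R)-6,8-bis(benzyloxy)-1-(tert-butyldimethylsilyloxy)-3-methyl-1,2-dihydronaphthalene | CC1=Cc2cc(OCc3ccccc3)cc(OCc3ccccc3)c2[C@H](O[Si](C)(C)C(C)(C)C)C1
F4 | step 8 | (1R,3R,4R) silyl ether cycloadduct (as 12, opposite configuration at C1, OTBS in place of OH) | C[C@@]12C[C@@H](O[Si](C)(C)C(C)(C)C)c3c(OCc4ccccc4)cc(OCc4ccccc4)cc3[C@@H]1C(=NO2)c1c(Br)cc(OCc2ccccc2)cc1OCc1ccccc1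
F5 | step 8 | (1R,3R,4R) alcohol, C1 epimer of 12 | C[C@@]12C[C@@H](O)c3c(OCc4ccccc4)cc(OCc4ccccc4)cc3[C@@H]1C(=NO2)c1c(Br)cc(OCc2ccccc2)cc1OCc1ccccc1
F6 | step 8 | coupled isoxazoline, C1 epimer of 16 | C[C@@]12C[C@@H](O)c3c(OCc4ccccc4)cc(OCc4ccccc4)cc3[C@@H]1C(=NO2)c1c(Cc2cc(OCc4ccccc4)cc(=O)o2)cc(OCc2ccccc2)cc1OCc1ccccc1
F7 | step 8 | (1R,3R,4S) diol ketone, C1 epimer of 18 | C[C@@]1(O)C[C@@H](O)c2c(OCc3ccccc3)cc(OCc3ccccc3)cc2[C@@H]1C(=O)c1c(Cc2cc(OCc3ccccc3)cc(=O)o2)cc(OCc2ccccc2)cc1OCc1ccccc1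
F8 | step 10 | aryl N-methoxy-N-methylacetamide (12 with Br replaced by CH2C(O)N(OMe)Me) | C[C@@]12C[C@H](O)c3c(OCc4ccccc4)cc(OCc4ccccc4)cc3[C@@H]1C(=NO2)c1c(CC(=O)N(C)OC)cc(OCc2ccccc2)cc1OCc1ccccc1
F9 | step 10 | β-keto dioxinone (12 with Br replaced by CH2C(O)CH2-(2,2-dimethyl-4-oxo-4H-1,3-dioxin-6-yl)) | C[C@@]12C[C@H](O)c3c(OCc4ccccc4)cc(OCc4ccccc4)cc3[C@@H]1C(=NO2)c1c(CC(=O)CC2=CC(=O)OC(C)(C)O2)cc(OCc2ccccc2)cc1OCc1ccccc1
F10 | step 10 | 4-hydroxypyranone (16 lacking the pyranone benzyl group) | C[C@@]12C[C@H](O)c3c(OCc4ccccc4)cc(OCc4ccccc4)cc3[C@@H]1C(=NO2)c1c(Cc2cc(O)cc(=O)o2)cc(OCc2ccccc2)cc1OCc1ccccc1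
F11 | step 11 | (3R,4R) isoxazoline-fused tetralone (16 oxidised at C1) | C[C@@]12CC(=O)c3c(OCc4ccccc4)cc(OCc4ccccc4)cc3[C@@H]1C(=NO2)c1c(Cc2cc(OCc4ccccc4)cc(=O)o2)cc(OCc2ccccc2)cc1OCc1ccccc1
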